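The octalin of the target is read as a rearranged drimane. Its cis methyls at C8 and quaternary C9, beside the tetrasubstituted C5=C10 bond shared by rings A and B, with the C4 gem-dimethyl untouched, are what a drimane C8 cation leaves after an H9-to-C8 shift, a C10-methyl-to-C9 shift and loss of H5. One BF3-triggered cascade on 11-(2,3,5,6-tetramethoxyphenyl)driman-8α-ol therefore sets both stereocentres and the alkene, relaying the C9/C10 configuration of (+)-sclareolide. That precursor comes from sclareolide by excision of one carbon, aryllithium addition and benzylic deoxygenation. Arene oxidation and selective hydrolysis then unveil the hydroxy-methoxy-quinone.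

Key step: step 7

Remark: drimane numbering is used for all decalin compounds (ring A = C1–C5/C10, ring B = C5–C10, C11 is the carbon on C9, C12 the methyl carbon on C8). The carbinol carbon C11 of compounds 3, 4, 8, 9 and 10 is drawn without a descriptor because its configuration has no bearing on the route and is removed in steps 3 and 6.

Step 1
Reactants: 1 (+)-sclareolide
Product: 3 11-hydroxysclareolide (hydroxyl on the lactone α-carbon C11), via sclareolide potassium enolate 2 (not isolated)
Conditions: KN(SiMe3)2, THF, −78 °C; 2-(phenylsulfonyl)-3-phenyloxaziridine, −78 °C; AcOH quench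
Reagents that add atoms: 2-(phenylsulfonyl)-3-phenyloxaziridine O=S(=O)(N1OC1c1ccccc1)c1ccccc1
Why: Enolate α-hydroxylation with an N-sulfonyloxaziridine (Davis oxidation) should oxygenate the γ-lactone at C11, attack being expected anti to the axial C8 and C10 methyls, and the new centre is inconsequential because step 3 destroys it.

Step 2
Reactants: 3 11-hydroxysclareolide
Product: 4 11-(hydroxymethyl)drimane-8α,11-diol (triol)
Conditions: LiAlH4, THF, 0 °C to rt; then H2O
Reagents that add atoms: none
Why: Hydride reduction of the α-hydroxy lactone with LiAlH4 should open the ring to the triol without touching C5, C8, C9 or C10.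

Step 3
Reactants: 4 11-(hydroxymethyl)drimane-8α,11-diol
Product: 5 8α-hydroxydriman-11-al
Conditions: NaIO4, THF/H2O, 0 °C to rt
Reagents that add atoms: none
Why: Periodate glycol cleavage (Malaprade reaction) should cut only the vicinal diol, since the C8 hydroxyl is 1,3-related and inert, releasing the extra carbon as formaldehyde and leaving the aldehyde on C9 in its equatorial β orientation.

Step 4
Reactants: 6 1,2,4,5-tetramethoxybenzene; 5 8α-hydroxydriman-11-al
Product: 8 11-(2,3,5,6-tetramethoxyphenyl)drimane-8α,11-diol, via 2,3,5,6-tetramethoxyphenyllithium 7 (not isolated)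
Conditions: n-BuLi, THF, 0 °C (6, 3 equiv); then 5 added slowly at −78 °C, to −20 °C; H2O
Reagents that add atoms: none
Why: Directed ortho-lithiation between two methoxy groups followed by 1,2-addition of the aryllithium to the aldehyde should give the carbinol, because inverse addition to excess 7 at −78 °C lets one equivalent deprotonate the C8 hydroxyl while carbonyl addition outruns retro-aldol cleavage, and either C11 epimer serves.

Step 5
Reactants: 8 11-(2,3,5,6-tetramethoxyphenyl)drimane-8α,11-diol
Product: 10 11-O-(methylsulfanylthiocarbonyl)-11-(2,3,5,6-tetramethoxyphenyl)drimane-8α,11-diol (benzylic S-methyl xanthate), via sodium xanthate salt 9 (not isolated)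
Conditions: NaH (1.1 equiv), THF, 0 °C; CS2; then MeI, 0 °C to rt
Reagents that add atoms: carbon disulfide S=C=S; iodomethane CI
Why: Xanthate formation (first half of a Barton–McCombie deoxygenation) should be selective because with about one equivalent of base only the secondary benzylic alkoxide is captured by CS2 and methylated, the hindered tertiary C8 hydroxyl staying free.

Step 6
Reactants: 10 benzylic S-methyl xanthate
Product: 11 11-(2,3,5,6-tetramethoxyphenyl)driman-8α-ol
Conditions: Bu3SnH, AIBN (cat.), toluene, 80 °C
Reagents that add atoms: none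
Why: Barton–McCombie radical deoxygenation should proceed by stannyl radical addition to the thiocarbonyl, β-scission to a benzylic C11 radical and hydrogen transfer from Bu3SnH, a neutral chain that leaves the tertiary alcohol, the methyl ethers and C9 untouched.

Step 7
Reactants: 11 11-(2,3,5,6-tetramethoxyphenyl)driman-8α-ol
Product: 12 (8S,9R)-rearranged 5(10)-ene: 1-{[(1R,2S)-1,2,5,5-tetramethyl-1,2,3,4,5,6,7,8-octahydronaphthalen-1-yl]methyl}-2,3,5,6-tetramethoxybenzene
Conditions: BF3·OEt2 (3 equiv), CH2Cl2, −78 to −20 °C; Et3N then aq NaHCO3 at −20 °C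
Reagents that add atoms: none
Why: BF3 should ionise the tertiary C8–O bond to the drimane C8 cation, after which axial H9 on the α face moves to C8, the axial β methyl on C10 follows to C9, and the C10 cation loses axial H5 to give the tetrasubstituted C5=C10 alkene; this is a Wagner–Meerwein 1,2-hydride then 1,2-methyl cascade of the kind established for BF3-treated 11-aryl drimane C8 cations. No ring is closed, the decalin being reorganised in place into the octalin. C8 (S) is fixed by suprafacial arrival of H9 on the α face, which leaves the C8 methyl β, and C9 (R) by suprafacial arrival of the C10 methyl on the β face, which pushes the arylmethyl group α, so both centres are dictated by the trans-diaxial H9/C10-methyl/H5 array inherited from sclareolide. The step has to stop at the 5(10)-ene without a further C4-methyl shift, 1(10)-ene formation or oxygen capture; low temperature, a cold basic quench and the stability of the tetrasubstituted alkene should hold it there. Because all four aryl oxygens are methyl ethers and the only free aryl position lies para to the side chain, neither cyclic ether formation nor Friedel–Crafts closure can drain the cations.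

Step 8
Reactants: 12 rearranged 5(10)-ene tetramethoxyarene
Product: 13 2,5-dimethoxy-3-{[(1R,2S)-1,2,5,5-tetramethyl-1,2,3,4,5,6,7,8-octahydronaphthalen-1-yl]methyl}-1,4-benzoquinone
Conditions: (NH4)2Ce(NO3)6 (2.5 equiv), MeCN/H2O, 0 °C
Reagents that add atoms: water O
Why: Oxidative demethylation by tetravalent cerium should convert a para pair of methoxy-bearing carbons into quinone carbonyls with water as the oxygen source, both para pairs leading to the same 2,5-dimethoxyquinone, and the electron-rich arene is oxidised far more readily than the tetrasubstituted alkene.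

Step 9
Reactants: 13 3-alkyl-2,5-dimethoxy-1,4-benzoquinone
Product: 15 target quinone (2-hydroxy-5-methoxy-3-alkyl-1,4-benzoquinone), via potassium quinonolate 14 (not isolated)
Conditions: KOH, MeOH/H2O, rt; then 1 M HCl, 0 °C
Reagents that add atoms: potassium hydroxide [K+].[OH-]
Why: Vinylogous ester saponification by addition–elimination of hydroxide should strike first the methoxy group next to the bulky side chain, which is twisted out of conjugation, and the resulting vinylogous carboxylate anion resists a second hydrolysis, so brief cold acidification gives the target.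

Compound list
1 | (+)-sclareolide | CC1(C)CCC[C@@]2(C)[C@H]1CC[C@@]3(C)OC(=O)C[C@H]23 | starting material
2 | sclareolide potassium enolate | CC1(C)CCC[C@@]2(C)[C@H]1CC[C@@]3(C)OC([O-])=C[C@H]23.[K+] | intermediate
3 | 11-hydroxysclareolide (C11 configuration open) | CC1(C)CCC[C@@]2(C)[C@H]1CC[C@@]3(C)OC(=O)C(O)[C@H]23 | intermediate
4 | 11-(hydroxymethyl)drimane-8α,11-diol | CC1(C)CCC[C@@]2(C)[C@H]1CC[C@@](C)(O)[C@@H]2C(O)CO | intermediate
5 | 8α-hydroxydriman-11-al | CC1(C)CCC[C@@]2(C)[C@H]1CC[C@@](C)(O)[C@@H]2C=O | intermediate
6 | 1,2,4,5-tetramethoxybenzene | COc1cc(OC)c(OC)cc1OC | starting material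
7 | 2,3,5,6-tetramethoxyphenyllithium | [Li]c1c(OC)c(OC)cc(OC)c1OC | intermediate
8 | 11-(2,3,5,6-tetramethoxyphenyl)drimane-8α,11-diol | CC1(C)CCC[C@@]2(C)[C@H]1CC[C@@](C)(O)[C@@H]2C(O)c3c(OC)c(OC)cc(OC)c3OC | intermediate
9 | sodium xanthate salt of 8 (benzylic oxygen) | CC1(C)CCC[C@@]2(C)[C@H]1CC[C@@](C)(O)[C@@H]2C(OC(=S)[S-])c3c(OC)c(OC)cc(OC)c3OC.[Na+] | intermediate
10 | benzylic S-methyl xanthate of 8 | CC1(C)CCC[C@@]2(C)[C@H]1CC[C@@](C)(O)[C@@H]2C(OC(=S)SC)c3c(OC)c(OC)cc(OC)c3OC | intermediate
11 | 11-(2,3,5,6-tetramethoxyphenyl)driman-8α-ol | CC1(C)CCC[C@@]2(C)[C@H]1CC[C@@](C)(O)[C@@H]2Cc3c(OC)c(OC)cc(OC)c3OC | intermediate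
12 | (8S,9R)-rearranged 5(10)-ene tetramethoxyarene | COc1cc(OC)c(OC)c(C[C@@]2(C)C3=C(CC[C@@H]2C)C(C)(C)CCC3)c1OC | intermediate
13 | 3-alkyl-2,5-dimethoxy-1,4-benzoquinone | COC1=CC(=O)C(OC)=C(C[C@@]2(C)C3=C(CC[C@@H]2C)C(C)(C)CCC3)C1=O | intermediate
14 | potassium quinonolate of the target | COC1=CC(=O)C([O-])=C(C[C@@]2(C)C3=C(CC[C@@H]2C)C(C)(C)CCC3)C1=O.[K+] | intermediate
15 | target quinone | COC1=CC(=O)C(O)=C(C[C@@]2(C)C3=C(CC[C@@H]2C)C(C)(C)CCC3)C1=O | target

Total step count: 9 steps. Longest linear sequence: 9 steps (1 to 15); arene 6 is bought and lithiated in the flask in step 4.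

Steps most likely to fail

Step 7. Ionisation of the tertiary C–O bond may need more warming than the cascade tolerates. It could then stall at simple proton loss next to C8, or overrun through a further methyl migration and acid isomerisation of the new alkene. The fallback sets out from 11 and comes back at 12. The alcohol would first be dehydrated under basic, non-rearranging conditions (SOCl2, pyridine, CH2Cl2, −20 to 0 °C) to 11-(2,3,5,6-tetramethoxyphenyl)drim-8(12)-ene F1, accompanied by 11-(2,3,5,6-tetramethoxyphenyl)drim-7-ene F2. The olefin mixture, both members of which protonate to the same C8 cation, would then be treated with BF3·OEt2 in CH2Cl2 at −50 to −20 °C. This is the substrate class for which the hydride/methyl shift sequence is established, and it should deliver 12.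

Step 5. Capture of the benzylic alkoxide may be diverted by the neighbouring C8 alkoxide closing onto the thiocarbonyl. On heating in step 6, the electron-rich benzylic xanthate may also eliminate or migrate from oxygen to sulfur before the radical chain consumes it. The fallback sets out from 8 and comes back at 11, bypassing steps 5 and 6. Selective acetylation of the secondary hydroxyl (Ac2O, DMAP, pyridine, 0 °C; the tertiary hydroxyl is inert) would give 11-acetoxy-11-(2,3,5,6-tetramethoxyphenyl)driman-8α-ol F3. Dissolving-metal cleavage of the benzylic C–O bond (Li, liquid NH3/THF, −78 °C, short contact, NH4Cl quench) would then give 11. The ester should be cleaved well before the highly alkoxylated ring is reduced.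

Step 4. Once the C8 hydroxyl is deprotonated, retro-aldol opening of ring B or enolisation at C9 may compete with carbonyl addition. The fallback sets out from 5 and comes back at 8. The tertiary hydroxyl would be capped first (Me3SiCl, imidazole, CH2Cl2, 0 °C) as 8α-(trimethylsilyloxy)driman-11-al F4. This aldehyde needs only a slight excess of 7 at −78 °C and should give 11-(2,3,5,6-tetramethoxyphenyl)-8α-(trimethylsilyloxy)driman-11-ol F5. K2CO3 in MeOH at rt would then remove the silyl group and return diol 8.

Further compounds
F1 | step 7 | 11-(2,3,5,6-tetramethoxyphenyl)drim-8(12)-ene | CC1(C)CCC[C@@]2(C)[C@H]1CCC(=C)[C@@H]2Cc3c(OC)c(OC)cc(OC)c3OC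
F2 | step 7 | 11-(2,3,5,6-tetramethoxyphenyl)drim-7-ene | CC1(C)CCC[C@@]2(C)[C@H]1CC=C(C)[C@@H]2Cc3c(OC)c(OC)cc(OC)c3OC
F3 | step 5 | 11-acetoxy-11-(2,3,5,6-tetramethoxyphenyl)driman-8α-ol | CC1(C)CCC[C@@]2(C)[C@H]1CC[C@@](C)(O)[C@@H]2C(OC(C)=O)c3c(OC)c(OC)cc(OC)c3OC
F4 | step 4 | 8α-(trimethylsilyloxy)driman-11-al | CC1(C)CCC[C@@]2(C)[C@H]1CC[C@@](C)(O[Si](C)(C)C)[C@@H]2C=O
F5 | step 4 | 11-(2,3,5,6-tetramethoxyphenyl)-8α-(trimethylsilyloxy)driman-11-ol | CC1(C)CCC[C@@]2(C)[C@H]1CC[C@@](C)(O[Si](C)(C)C)[C@@H]2C(O)c3c(OC)c(OC)cc(OC)c3OC
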